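The ring is numbered O1, C2 (guaiacyl), C3 (CH2O-acyl), C4 (=CH-guaiacyl), C5 (CH2), and the target is (2R,3S,4E) with C2/C3 trans. The last disconnections are the two aryl silyl ethers and the 4-hydroxybenzoate (Mitsunobu at C3-CH2OH). The CH2OH is traced back to a C3 tert-butyl ester.
Enabling feature: C4 of the tetrahydrofuran carries an exocyclic C=C, so C3-C4(=CHAr)-C5 is a trimethylenemethane unit and the remaining ring atoms O1-C2(Ar) are the C=O of vanillin. At the ester oxidation level C3 is a stabilised carbanion, and the electron-rich guaiacyl on the exocyclic carbon stabilises the allyl cation C5-C4-CHAr.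
Key disconnection: C2-C3 and O1-C5 together, by an enantioselective Pd-catalysed (3+2) cycloaddition of an ester- and aryl-substituted Pd-trimethylenemethane zwitterion with O-TIPS-vanillin. The zwitterion comes from an achiral, acyclic allylic Boc carbonate, and the step makes the ring and both stereocentres and keeps the E alkene.
The donor comes in three steps from the same O-TIPS-vanillin: Horner-Wadsworth-Emmons reaction with a mixed ethyl/tert-butyl phosphonosuccinate, selective DIBAL-H reduction, Boc carbonate.
Ring order: the three benzene rings are bought, and the tetrahydrofuran is the only ring formed, in the key step.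

Key step: step 6

Assumption: for the new donor of step 6 the sense of induction cannot be derived safely from a model. The two ligand enantiomers are equally available, and the route is written for the one that gives the (2R,3R) ester.

Step 1
Reactants: 1 vanillin (4-hydroxy-3-methoxybenzaldehyde)
Product: 2 3-methoxy-4-(triisopropylsilyloxy)benzaldehyde (O-TIPS-vanillin)
Conditions: TIPSCl, imidazole, DMF, rt
Reagents that add atoms: triisopropylsilyl chloride (TIPSCl), CC(C)[Si](Cl)(C(C)C)C(C)C
Why: Imidazole-promoted silyl ether formation at the acidic phenol; the bulky TIPS ether should survive phosphonate anions, hydride reagents and hindered alkoxide and leaves with fluoride at the end.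

Step 2
Reactants: 3 triethyl phosphonoacetate; 4 tert-butyl bromoacetate
Product: 5 4-tert-butyl 1-ethyl 2-(diethoxyphosphoryl)butanedioate (racemic)
Conditions: NaH, THF, 0 °C; then 4, 0 °C → rt
Reagents that add atoms: none
Why: SN2 C-alkylation of the stabilised phosphonoacetate anion with a reactive α-bromo ester gives a phosphonosuccinate with two esters of different size; its stereocentre is racemic and is lost in step 3.

Step 3
Reactants: 5 4-tert-butyl 1-ethyl 2-(diethoxyphosphoryl)butanedioate; 2 O-TIPS-vanillin
Product: 6 4-tert-butyl 1-ethyl (2E)-2-[3-methoxy-4-(triisopropylsilyloxy)benzylidene]butanedioate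
Conditions: NaH, THF, 0 °C; then 2, 0 °C → rt
Reagents that add atoms: none
Why: Horner-Wadsworth-Emmons olefination, in which α-substituted phosphonoacetates and aromatic aldehydes should give the E alkene (aryl trans to CO2Et, cis to CH2CO2tBu).

Step 4
Reactants: 6 4-tert-butyl 1-ethyl (2E)-2-[3-methoxy-4-(triisopropylsilyloxy)benzylidene]butanedioate
Product: 7 tert-butyl (3E)-3-(hydroxymethyl)-4-[3-methoxy-4-(triisopropylsilyloxy)phenyl]but-3-enoate
Conditions: DIBAL-H (2.2 equiv), CH2Cl2, −78 °C; aq. Rochelle salt
Reagents that add atoms: none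
Why: Chemoselective DIBAL-H 1,2-reduction of the unhindered conjugated ethyl ester, while the bulky tert-butyl ester is shielded at −78 °C and also holds back lactonisation of the γ-hydroxy ester.

Step 5
Reactants: 7 tert-butyl (3E)-3-(hydroxymethyl)-4-[3-methoxy-4-(triisopropylsilyloxy)phenyl]but-3-enoate
Product: 8 tert-butyl (3E)-3-{[(tert-butoxycarbonyl)oxy]methyl}-4-[3-methoxy-4-(triisopropylsilyloxy)phenyl]but-3-enoate
Conditions: Boc2O, DMAP (cat.), CH2Cl2, 0 °C → rt
Reagents that add atoms: di-tert-butyl dicarbonate (Boc2O), CC(C)(C)OC(=O)OC(=O)OC(C)(C)C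
Why: DMAP-catalysed O-acylation of a primary allylic alcohol gives the carbonate, which serves in step 6 both as the leaving group and as the hidden base.

Step 6
Reactants: 8 tert-butyl (3E)-3-{[(tert-butoxycarbonyl)oxy]methyl}-4-[3-methoxy-4-(triisopropylsilyloxy)phenyl]but-3-enoate; 2 O-TIPS-vanillin
Product: 11 tert-butyl (2R,3R,4E)-4-[3-methoxy-4-(triisopropylsilyloxy)benzylidene]-2-[3-methoxy-4-(triisopropylsilyloxy)phenyl]tetrahydrofuran-3-carboxylate, via Pd-TMM zwitterion 9 (not isolated), via allyl-Pd aldolate 10 (not isolated)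
Conditions: Pd2(dba)3·CHCl3 (2.5 mol %), L* = BINOL-derived phosphoramidite of trans-2,5-di(2-naphthyl)pyrrolidine (11 mol %; the diastereomer with opposite descriptors at axis and centres, as the single enantiomer that delivers the drawn configuration), 2 (1.5 equiv), 4 Å MS, toluene, slow addition of 8, 0 °C → rt
Reagents that add atoms: none
Why: Proposed new method: Pd(0) ionises the allylic carbonate of 8 to a syn-aryl η3-allyl cation, the tert-butoxide released with CO2 removes the ester α-proton beside the cationic allyl unit to give the ester-stabilised Pd-trimethylenemethane zwitterion 9, its carbanion adds to the C=O of 2 to give aldolate 10, and the alkoxide then attacks the CH2 terminus of the allyl unit anti to Pd, so the event is a stepwise (3+2) cycloaddition that returns Pd(0). The closest known reaction types are the enantioselective Pd-trimethylenemethane cycloaddition of aryl aldehydes to 4-methylenetetrahydrofurans, the base-free generation of acceptor-substituted trimethylenemethane donors from 2-(acceptor-methyl)allyl carbonates and the Pd-catalysed aldol/O-allylation (3+2) of vinylcyclopropane diesters with aldehydes; new is the donor that bears an ester and an aryl group at two different termini in combination with an aldehyde acceptor. The one ring formed, the tetrahydrofuran, closes by intramolecular O-allylation at C5, a 5-exo-tet-type displacement of Pd (5-endo if counted on the allyl π system), the closure common to all Pd-trimethylenemethane cycloadditions. C2 is controlled by the chiral phosphoramidite-Pd fragment, which stays bound to the allyl part of 10 while the reversible aldol addition and the irreversible ring closure select one aldehyde face, and C3 is controlled by C2, since closure with the C2 aryl and the C3 ester trans on the forming envelope should be fastest and the acidic C3-H lets a cis isomer equilibrate to the more stable trans ester. The step needs C-C bond formation at the ester-bearing terminus (secured by the ester, which localises the negative charge, and by the electron-rich guaiacyl ring, which keeps its carbon in the cationic allyl part), O-attack at CH2 instead of CHAr (less hindered terminus, styrene conjugation retained) and the E alkene (the E carbonate gives the syn-aryl allyl unit, and syn/anti exchange would need an unfavourable η1-benzylic Pd form). Self-alkylation of 9 is held down by slow addition of 8 to an excess of 2, and the hindered tert-butoxide from the Boc carbonate should attack neither the allyl unit nor the TIPS ethers.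

Step 7
Reactants: 11 tert-butyl (2R,3R,4E)-4-[3-methoxy-4-(triisopropylsilyloxy)benzylidene]-2-[3-methoxy-4-(triisopropylsilyloxy)phenyl]tetrahydrofuran-3-carboxylate
Product: 12 {(2R,3S,4E)-4-[3-methoxy-4-(triisopropylsilyloxy)benzylidene]-2-[3-methoxy-4-(triisopropylsilyloxy)phenyl]tetrahydrofuran-3-yl}methanol
Conditions: LiAlH4, Et2O, −20 → 0 °C; aq. Rochelle salt
Reagents that add atoms: none
Why: LiAlH4 ester reduction, in which hydride addition to the C=O should outrun deprotonation at C3; no bond at a stereocentre is touched (the descriptor of C3 changes only by priority) and C3 is no longer acidic afterwards.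

Step 8
Reactants: 12 {(2R,3S,4E)-4-[3-methoxy-4-(triisopropylsilyloxy)benzylidene]-2-[3-methoxy-4-(triisopropylsilyloxy)phenyl]tetrahydrofuran-3-yl}methanol; 13 4-hydroxybenzoic acid
Product: 14 {(2R,3S,4E)-4-[3-methoxy-4-(triisopropylsilyloxy)benzylidene]-2-[3-methoxy-4-(triisopropylsilyloxy)phenyl]tetrahydrofuran-3-yl}methyl 4-hydroxybenzoate
Conditions: PPh3, DIAD, 13 (1.3 equiv), THF, 0 °C → rt
Reagents that add atoms: none
Why: Mitsunobu esterification, in which the carboxylic acid is far more acidic than its own phenol, so only the carboxylate is alkylated, and the displacement takes place at a CH2 group so no stereocentre is affected.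

Step 9
Reactants: 14 {(2R,3S,4E)-4-[3-methoxy-4-(triisopropylsilyloxy)benzylidene]-2-[3-methoxy-4-(triisopropylsilyloxy)phenyl]tetrahydrofuran-3-yl}methyl 4-hydroxybenzoate
Product: 15 agastenol
Conditions: TBAF, AcOH (slight excess over TBAF), THF, 0 °C
Reagents that add atoms: none
Why: Fluoride-induced cleavage of the two aryl silyl ethers, with the acetic acid buffer keeping the phenols protonated so that the benzoate should not be cleaved and the p-hydroxybenzyl ether C2-O1 should not open by way of a quinone methide.

Compound list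
1 | vanillin | COc1cc(C=O)ccc1O | starting material
2 | 3-methoxy-4-(triisopropylsilyloxy)benzaldehyde | COc1cc(C=O)ccc1O[Si](C(C)C)(C(C)C)C(C)C | intermediate
3 | triethyl phosphonoacetate | CCOC(=O)CP(=O)(OCC)OCC | starting material
4 | tert-butyl bromoacetate | CC(C)(C)OC(=O)CBr | starting material
5 | 4-tert-butyl 1-ethyl 2-(diethoxyphosphoryl)butanedioate (racemic) | CCOC(=O)C(CC(=O)OC(C)(C)C)P(=O)(OCC)OCC | intermediate
6 | 4-tert-butyl 1-ethyl (2E)-2-[3-methoxy-4-(triisopropylsilyloxy)benzylidene]butanedioate | COc1cc(/C=C(/C(=O)OCC)CC(=O)OC(C)(C)C)ccc1O[Si](C(C)C)(C(C)C)C(C)C | intermediate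
7 | tert-butyl (3E)-3-(hydroxymethyl)-4-[3-methoxy-4-(triisopropylsilyloxy)phenyl]but-3-enoate | COc1cc(/C=C(/CO)CC(=O)OC(C)(C)C)ccc1O[Si](C(C)C)(C(C)C)C(C)C | intermediate
8 | tert-butyl (3E)-3-{[(tert-butoxycarbonyl)oxy]methyl}-4-[3-methoxy-4-(triisopropylsilyloxy)phenyl]but-3-enoate | COc1cc(/C=C(/COC(=O)OC(C)(C)C)CC(=O)OC(C)(C)C)ccc1O[Si](C(C)C)(C(C)C)C(C)C | intermediate
9 | ester-stabilised Pd-trimethylenemethane zwitterion (drawn as the σ-allyl form, ligand omitted) | COc1cc(/C=C(/C[Pd+])[CH-]C(=O)OC(C)(C)C)ccc1O[Si](C(C)C)(C(C)C)C(C)C | intermediate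
10 | allyl-Pd aldolate, syn series (drawn as the σ-allyl form, ligand omitted) | COc1cc(/C=C(/C[Pd+])[C@H]([C@@H]([O-])c2ccc(O[Si](C(C)C)(C(C)C)C(C)C)c(OC)c2)C(=O)OC(C)(C)C)ccc1O[Si](C(C)C)(C(C)C)C(C)C | intermediate
11 | tert-butyl (2R,3R,4E)-4-[3-methoxy-4-(triisopropylsilyloxy)benzylidene]-2-[3-methoxy-4-(triisopropylsilyloxy)phenyl]tetrahydrofuran-3-carboxylate | COc1cc(/C=C2/CO[C@@H](c3ccc(O[Si](C(C)C)(C(C)C)C(C)C)c(OC)c3)[C@@H]2C(=O)OC(C)(C)C)ccc1O[Si](C(C)C)(C(C)C)C(C)C | intermediate
12 | {(2R,3S,4E)-4-[3-methoxy-4-(triisopropylsilyloxy)benzylidene]-2-[3-methoxy-4-(triisopropylsilyloxy)phenyl]tetrahydrofuran-3-yl}methanol | COc1cc(/C=C2/CO[C@@H](c3ccc(O[Si](C(C)C)(C(C)C)C(C)C)c(OC)c3)[C@@H]2CO)ccc1O[Si](C(C)C)(C(C)C)C(C)C | intermediate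
13 | 4-hydroxybenzoic acid | O=C(O)c1ccc(O)cc1 | starting material
14 | bis-TIPS ether of agastenol | COc1cc(/C=C2/CO[C@@H](c3ccc(O[Si](C(C)C)(C(C)C)C(C)C)c(OC)c3)[C@@H]2COC(=O)c2ccc(O)cc2)ccc1O[Si](C(C)C)(C(C)C)C(C)C | intermediate
15 | agastenol | COc1cc(/C=C2/CO[C@@H](c3ccc(O)c(OC)c3)[C@@H]2COC(=O)c2ccc(O)cc2)ccc1O | target

Total step count: 9.
Longest linear sequence: 8 (steps 1 and 3-9 from vanillin; the same length from triethyl phosphonoacetate through steps 2-9).

Steps most likely to fail

1. Step 6. Several processes may defeat it.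
- Self-alkylation of the zwitterion may outrun its addition to the electron-rich aldehyde.
- Retro-aldol cleavage may win over a slow O-allylation.
- Syn/anti isomerisation of the allyl unit may erode the alkene geometry.
- Closure may take place at the benzylic terminus.
- The facial selectivity may be poor.
- The C=C may migrate into conjugation with the ester.

The fallback makes the same two bonds stepwise with known chemistry. It sets out from 7 (with 2) and comes back at 12, so that it replaces steps 5-7. Silylation of 7 (TBSCl, imidazole, DMF) gives the allylic TBS ether F1. TMSOTf/2,6-lutidine followed by aqueous work-up cleaves only the tert-butyl ester and gives the carboxylic acid F2, which is coupled (DCC, DMAP) with commercial (R)-4-benzyloxazolidin-2-one to the N-acyl oxazolidinone F3. An Evans syn aldol reaction (Bu2BOTf, iPr2NEt, CH2Cl2, −78 °C, then 2) forms C2-C3. It sets both centres through the chair transition state of the Z boron enolate under auxiliary control and gives the syn aldol F4, whose configuration maps onto the 2,3-trans ring. HF·pyridine buffered with pyridine removes the primary alkyl TBS ether and gives the diol F5. MsCl/Et3N at −20 °C sulfonylates only the primary allylic alcohol to the allylic mesylate F6. On warming, the benzylic hydroxyl displaces the mesylate (5-exo-tet, no π-allyl species, so the alkene geometry is kept) to give the tetrahydrofuran imide F7. LiBH4 (Et2O, MeOH) removes the auxiliary reductively and gives 12.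

2. Step 4. The tert-butyl ester may be reduced as well, the aluminium alkoxide may attack it with lactonisation, or conjugate reduction may compete. The fallback replaces ester differentiation by hydride size with acid activation. It sets out from 5 (with 2) and comes back at 7. One equivalent of NaOH in aqueous EtOH hydrolyses only the ethyl carboxylate of 5, before any silyl ether is present, and gives the phosphono acid F8. The Horner-Wadsworth-Emmons reaction of its dianion (NaH, 2.1 equiv, THF) with 2 gives the E-configured conjugated acid F9. Isobutyl chloroformate/N-methylmorpholine converts it into the mixed carbonic anhydride F10, and NaBH4 (THF/MeOH, −15 °C) reduces this to 7 without touching the tert-butyl ester.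

3. Step 8. Displacement at the β-branched CH2 may be slow, so that alkylation of the phenol oxygen or elimination of the activated alcohol to the conjugated diene takes over. The fallback inverts the polarity, with the alcohol acting as nucleophile. It sets out from 12 and comes back at 14. Steglich acylation of 12 with commercial 4-acetoxybenzoic acid (EDC·HCl, DMAP, CH2Cl2) gives the 4-acetoxybenzoate F11. Pyrrolidine (CH2Cl2, 0 °C) cleaves the aryl acetate by aminolysis, while the alkyl benzoate and the TIPS ethers should stay, to give 14.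

Further compounds
F1 | step 6 | tert-butyl (3E)-3-{[(tert-butyldimethylsilyl)oxy]methyl}-4-[3-methoxy-4-(triisopropylsilyloxy)phenyl]but-3-enoate | COc1cc(/C=C(/CO[Si](C)(C)C(C)(C)C)CC(=O)OC(C)(C)C)ccc1O[Si](C(C)C)(C(C)C)C(C)C
F2 | step 6 | (3E)-3-{[(tert-butyldimethylsilyl)oxy]methyl}-4-[3-methoxy-4-(triisopropylsilyloxy)phenyl]but-3-enoic acid | COc1cc(/C=C(/CO[Si](C)(C)C(C)(C)C)CC(=O)O)ccc1O[Si](C(C)C)(C(C)C)C(C)C
F3 | step 6 | (4R)-4-benzyl-3-[(3E)-3-{[(tert-butyldimethylsilyl)oxy]methyl}-4-aryl-but-3-enoyl]oxazolidin-2-one (aryl = 3-methoxy-4-(triisopropylsilyloxy)phenyl) | COc1cc(/C=C(/CO[Si](C)(C)C(C)(C)C)CC(=O)N2[C@H](Cc3ccccc3)COC2=O)ccc1O[Si](C(C)C)(C(C)C)C(C)C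
F4 | step 6 | syn aldol, (αR,βR), of F3 with 2 | COc1cc(/C=C(/CO[Si](C)(C)C(C)(C)C)[C@H]([C@@H](O)c2ccc(O[Si](C(C)C)(C(C)C)C(C)C)c(OC)c2)C(=O)N2[C@H](Cc3ccccc3)COC2=O)ccc1O[Si](C(C)C)(C(C)C)C(C)C
F5 | step 6 | diol from F4 (allylic CH2OH free) | COc1cc(/C=C(/CO)[C@H]([C@@H](O)c2ccc(O[Si](C(C)C)(C(C)C)C(C)C)c(OC)c2)C(=O)N2[C@H](Cc3ccccc3)COC2=O)ccc1O[Si](C(C)C)(C(C)C)C(C)C
F6 | step 6 | primary allylic mesylate of F5 | COc1cc(/C=C(/COS(C)(=O)=O)[C@H]([C@@H](O)c2ccc(O[Si](C(C)C)(C(C)C)C(C)C)c(OC)c2)C(=O)N2[C@H](Cc3ccccc3)COC2=O)ccc1O[Si](C(C)C)(C(C)C)C(C)C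
F7 | step 6 | (2R,3R,4E)-tetrahydrofuran-3-carbonyl imide of (R)-4-benzyloxazolidin-2-one | COc1cc(/C=C2/CO[C@@H](c3ccc(O[Si](C(C)C)(C(C)C)C(C)C)c(OC)c3)[C@@H]2C(=O)N2[C@H](Cc3ccccc3)COC2=O)ccc1O[Si](C(C)C)(C(C)C)C(C)C
F8 | step 4 | 4-tert-butoxy-2-(diethoxyphosphoryl)-4-oxobutanoic acid (racemic) | CCOP(=O)(OCC)C(CC(=O)OC(C)(C)C)C(=O)O
F9 | step 4 | (2E)-4-tert-butoxy-2-[3-methoxy-4-(triisopropylsilyloxy)benzylidene]-4-oxobutanoic acid | COc1cc(/C=C(/C(=O)O)CC(=O)OC(C)(C)C)ccc1O[Si](C(C)C)(C(C)C)C(C)C
F10 | step 4 | isobutyl carbonic mixed anhydride of F9 | COc1cc(/C=C(/C(=O)OC(=O)OCC(C)C)CC(=O)OC(C)(C)C)ccc1O[Si](C(C)C)(C(C)C)C(C)C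
F11 | step 8 | 4-acetoxybenzoate of 12 | COc1cc(/C=C2/CO[C@@H](c3ccc(O[Si](C(C)C)(C(C)C)C(C)C)c(OC)c3)[C@@H]2COC(=O)c2ccc(OC(C)=O)cc2)ccc1O[Si](C(C)C)(C(C)C)C(C)C
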